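Everything rests on cutting the C4–C4a bond of ring C. That leaves an (S)-3-aryl-3-aryloxypropanoic acid whose aryloxy part, the future ring A, is a 4-geranyl-3,5-bis(methoxymethoxy)phenyl ether. This ring has a mirror axis through the geranyl-bearing carbon (future C6) and the C8a–O1 bond, so the two carbons ortho to O1 (future C4a and C8) are identical. Intramolecular Friedel–Crafts acylation through a mixed trifluoroacetic anhydride therefore forms C4–C4a, closes ring C and places the geranyl group at C6 in one operation, with no C6/C8 choice to control. C2 is set beforehand by asymmetric transfer hydrogenation followed by Mitsunobu inversion and is not touched in the ring closure.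

Key step: step 10

Remark on the chemistry: the transfer hydrogenation is assumed to follow the usual facial sense for aryl ketones (R,R catalyst gives the R carbinol); the configuration of 14 would be checked before it is carried on.

Step 1
Reactants: 1 phloroglucinol (benzene-1,3,5-triol), in threefold excess
Product: 2 5-[(triisopropylsilyl)oxy]benzene-1,3-diol
Conditions: TIPSCl (1.0 equiv), imidazole (2 equiv), DMF, 0 °C to rt; excess 1 washed out with water
Reagents that add atoms: triisopropylsilyl chloride, CC(C)[Si](Cl)(C(C)C)C(C)C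
Why: Imidazole-promoted O-silylation of a phenol, in which the three hydroxyls of 1 are equivalent, so the excess of triol and the bulk of the silyl group should hold the reaction at the mono-ether and mark the oxygen that becomes O1.

Step 2
Reactants: 2 5-[(triisopropylsilyl)oxy]benzene-1,3-diol
Product: 3 [3,5-bis(methoxymethoxy)phenoxy]triisopropylsilane
Conditions: MOMCl (3 equiv), iPr2NEt (4 equiv), CH2Cl2, 0 °C to rt
Reagents that add atoms: chloromethyl methyl ether, COCCl
Why: Amine-mediated O-alkylation of both remaining phenols with the chloromethyl ether (acetal formation) leaves the aryl silyl ether in place and installs the two groups that direct the metalation.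

Step 3
Reactants: 3 [3,5-bis(methoxymethoxy)phenoxy]triisopropylsilane; 4 geranyl bromide [(2E)-1-bromo-3,7-dimethylocta-2,6-diene]
Product: 6 {4-[(2E)-3,7-dimethylocta-2,6-dien-1-yl]-3,5-bis(methoxymethoxy)phenoxy}triisopropylsilane, via aryllithium 5 (not isolated)
Conditions: n-BuLi (1.2 equiv), THF, 0 °C; then CuI (10 mol%), 4 (1.3 equiv), −78 °C to 0 °C
Reagents that add atoms: none
Why: Directed ortho-metalation removes the one proton flanked by both methoxymethoxy groups (the carbons next to the bulky silyloxy group have only one directing neighbour), and copper-catalysed allylic substitution at the primary carbon of 4 should give the linear E-geranyl arene.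

Step 4
Reactants: 6 {4-[(2E)-3,7-dimethylocta-2,6-dien-1-yl]-3,5-bis(methoxymethoxy)phenoxy}triisopropylsilane
Product: 7 4-[(2E)-3,7-dimethylocta-2,6-dien-1-yl]-3,5-bis(methoxymethoxy)phenol
Conditions: TBAF (1.1 equiv), AcOH (1.1 equiv), THF, 0 °C
Reagents that add atoms: none
Why: Fluoride-induced cleavage of the aryl silyl ether, driven by the Si–F bond and buffered by acetic acid, frees only the oxygen that becomes O1 and leaves the acetals and alkenes alone.

Step 5
Reactants: 8 4-acetoxybenzoic acid; 9 Meldrum's acid (2,2-dimethyl-1,3-dioxane-4,6-dione)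
Product: 11 5-[(4-acetoxyphenyl)(hydroxy)methylidene]-2,2-dimethyl-1,3-dioxane-4,6-dione, via 4-acetoxybenzoyl chloride 10 (not isolated)
Conditions: (COCl)2, DMF (cat.), CH2Cl2, 0 °C to rt, evaporate; then 9, pyridine (2.2 equiv), CH2Cl2, 0 °C; cold 1 M HCl wash
Reagents that add atoms: none
Why: C-Acylation of Meldrum's acid by the acid chloride (first half of the Oikawa–Yonemitsu β-keto ester synthesis) runs under pyridine buffering at 0 °C, where the aryl acetate meets no competent nucleophile.

Step 6
Reactants: 11 5-[(4-acetoxyphenyl)(hydroxy)methylidene]-2,2-dimethyl-1,3-dioxane-4,6-dione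
Product: 13 prop-2-en-1-yl 3-(4-acetoxyphenyl)-3-oxopropanoate, via acylketene 12 (not isolated)
Conditions: allyl alcohol (3 equiv), toluene, 90 °C
Reagents that add atoms: allyl alcohol, C=CCO
Why: Thermal cycloreversion of the acyl Meldrum's acid releases acetone and CO2 and gives an acylketene that allyl alcohol traps, a neutral β-keto ester synthesis that keeps the phenolic acetate.

Step 7
Reactants: 13 prop-2-en-1-yl 3-(4-acetoxyphenyl)-3-oxopropanoate
Product: 14 prop-2-en-1-yl (3R)-3-(4-acetoxyphenyl)-3-hydroxypropanoate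
Conditions: RuCl[(R,R)-TsDPEN](p-cymene) (1 mol%), HCO2H/Et3N (5:2), EtOAc, 30 °C
Reagents that add atoms: none
Why: Noyori–Ikariya asymmetric transfer hydrogenation delivers hydride and proton through an outer-sphere six-membered transition state to the Si face of the aryl ketone (aryl group held under the cymene ligand of the R,R catalyst), which sets the R carbinol, and since no H2 is used the allyl ester alkene and the aryl acetate should survive.

Step 8
Reactants: 7 4-[(2E)-3,7-dimethylocta-2,6-dien-1-yl]-3,5-bis(methoxymethoxy)phenol; 14 prop-2-en-1-yl (3R)-3-(4-acetoxyphenyl)-3-hydroxypropanoate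
Product: 15 prop-2-en-1-yl (3S)-3-(4-acetoxyphenyl)-3-{4-[(2E)-3,7-dimethylocta-2,6-dien-1-yl]-3,5-bis(methoxymethoxy)phenoxy}propanoate
Conditions: PPh3 (1.5 equiv), DIAD (1.5 equiv, slow addition), toluene, −20 °C to 0 °C
Reagents that add atoms: none
Why: Mitsunobu etherification, in which the phenoxide of 7 displaces the oxyphosphonium group of 14 by SN2 with inversion (R to S), the electron-poor 4-acetoxyphenyl group disfavouring ionisation and the cold non-polar medium holding back β-elimination to the cinnamate.

Step 9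
Reactants: 15 prop-2-en-1-yl (3S)-3-(4-acetoxyphenyl)-3-{4-[(2E)-3,7-dimethylocta-2,6-dien-1-yl]-3,5-bis(methoxymethoxy)phenoxy}propanoate
Product: 16 (3S)-3-(4-acetoxyphenyl)-3-{4-[(2E)-3,7-dimethylocta-2,6-dien-1-yl]-3,5-bis(methoxymethoxy)phenoxy}propanoic acid
Conditions: Pd(PPh3)4 (5 mol%), N-methylaniline (3 equiv), THF, rt; pH 4 citrate wash
Reagents that add atoms: none
Why: Tsuji–Trost deallylation, in which zerovalent palladium ionises the allyl ester to a π-allyl complex that the weakly nucleophilic aniline intercepts, frees the acid without base, so neither β-elimination of the aryloxy group nor loss of the acetate or acetals is expected.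

Step 10
Reactants: 16 (3S)-3-(4-acetoxyphenyl)-3-{4-[(2E)-3,7-dimethylocta-2,6-dien-1-yl]-3,5-bis(methoxymethoxy)phenoxy}propanoic acid
Product: 18 (2S)-2-(4-acetoxyphenyl)-6-[(2E)-3,7-dimethylocta-2,6-dien-1-yl]-5,7-bis(methoxymethoxy)-2,3-dihydro-4H-chromen-4-one, via mixed anhydride 17 (not isolated)
Conditions: TFAA (1.2 equiv), 2,6-di-tert-butyl-4-methylpyridine (2.5 equiv), CH2Cl2 (0.02 M), −40 °C to 0 °C; pH 7 phosphate quench
Reagents that add atoms: none
Why: TFAA turns the acid into the mixed anhydride 17, whose acyl carbon is attacked by a ring carbon ortho to O1 (also ortho to one methoxymethoxy group and para to the other), and the Wheland intermediate gives its proton to the hindered pyridine; this is intramolecular Friedel–Crafts acylation, the standard way from 3-aryloxypropanoic acids to chroman-4-ones. Ring C closes in the 6-exo-trig mode at the acyl carbon, forming C4–C4a. No stereocentre is created; C2 takes no part in bond making or breaking, and the 4-acetoxyphenyl group together with the buffer disfavours ionisation of the benzylic C2–O1 bond, so the S configuration should persist. Regioselectivity is not needed, because the mirror axis through C6 and C8a makes the two ortho carbons identical and either closure gives the 6-geranyl isomer. The selectivity that is needed is acylation of ring A in preference to protonation or acylation of the geranyl alkenes and to acetal cleavage; it rests on the high nucleophilicity of the trioxygenated ring, the six-membered intramolecular transition state, the near-stoichiometric TFAA and the base that traps both equivalents of CF3CO2H.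

Step 11
Reactants: 18 (2S)-2-(4-acetoxyphenyl)-6-[(2E)-3,7-dimethylocta-2,6-dien-1-yl]-5,7-bis(methoxymethoxy)-2,3-dihydro-4H-chromen-4-one
Product: 19 Bonannione A, (2S)-6-[(2E)-3,7-dimethylocta-2,6-dien-1-yl]-5,7-dihydroxy-2-(4-hydroxyphenyl)-2,3-dihydro-4H-chromen-4-one
Conditions: HCl in MeOH (1.25 M), 40 °C, followed by HPLC and stopped at full conversion; pH 6 phosphate buffer
Reagents that add atoms: none
Why: Acid-catalysed methanolysis exchanges both methoxymethyl acetals to dimethoxymethane and transesterifies the aryl acetate to methyl acetate, and the short exposure at moderate temperature should leave the geranyl alkenes and the C2 configuration untouched.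

Compound list
1 | phloroglucinol (benzene-1,3,5-triol) | Oc1cc(O)cc(O)c1 | starting material
2 | 5-[(triisopropylsilyl)oxy]benzene-1,3-diol | CC(C)[Si](Oc1cc(O)cc(O)c1)(C(C)C)C(C)C | intermediate
3 | [3,5-bis(methoxymethoxy)phenoxy]triisopropylsilane | COCOc1cc(OCOC)cc(O[Si](C(C)C)(C(C)C)C(C)C)c1 | intermediate
4 | geranyl bromide, (2E)-1-bromo-3,7-dimethylocta-2,6-diene | CC(C)=CCC/C(C)=C/CBr | starting material
5 | {2,6-bis(methoxymethoxy)-4-[(triisopropylsilyl)oxy]phenyl}lithium | [Li]c1c(OCOC)cc(O[Si](C(C)C)(C(C)C)C(C)C)cc1OCOC | intermediate (not isolated)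
6 | {4-[(2E)-3,7-dimethylocta-2,6-dien-1-yl]-3,5-bis(methoxymethoxy)phenoxy}triisopropylsilane | CC(C)=CCC/C(C)=C/Cc1c(OCOC)cc(O[Si](C(C)C)(C(C)C)C(C)C)cc1OCOC | intermediate
7 | 4-[(2E)-3,7-dimethylocta-2,6-dien-1-yl]-3,5-bis(methoxymethoxy)phenol | CC(C)=CCC/C(C)=C/Cc1c(OCOC)cc(O)cc1OCOC | intermediate
8 | 4-acetoxybenzoic acid | CC(=O)Oc1ccc(cc1)C(O)=O | starting material
9 | Meldrum's acid, 2,2-dimethyl-1,3-dioxane-4,6-dione | CC1(C)OC(=O)CC(=O)O1 | starting material
10 | 4-acetoxybenzoyl chloride | CC(=O)Oc1ccc(cc1)C(Cl)=O | intermediate (not isolated)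
11 | 5-[(4-acetoxyphenyl)(hydroxy)methylidene]-2,2-dimethyl-1,3-dioxane-4,6-dione | CC(=O)Oc1ccc(cc1)C(O)=C1C(=O)OC(C)(C)OC1=O | intermediate
12 | (4-acetoxybenzoyl)ketene | CC(=O)Oc1ccc(cc1)C(=O)C=C=O | intermediate (not isolated)
13 | prop-2-en-1-yl 3-(4-acetoxyphenyl)-3-oxopropanoate | C=CCOC(=O)CC(=O)c1ccc(OC(C)=O)cc1 | intermediate
14 | prop-2-en-1-yl (3R)-3-(4-acetoxyphenyl)-3-hydroxypropanoate | C=CCOC(=O)C[C@@H](O)c1ccc(OC(C)=O)cc1 | intermediate
15 | prop-2-en-1-yl (3S)-3-(4-acetoxyphenyl)-3-{4-[(2E)-3,7-dimethylocta-2,6-dien-1-yl]-3,5-bis(methoxymethoxy)phenoxy}propanoate | C=CCOC(=O)C[C@@H](c1ccc(OC(C)=O)cc1)Oc1cc(OCOC)c(C/C=C(\C)CCC=C(C)C)c(OCOC)c1 | intermediate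
16 | (3S)-3-(4-acetoxyphenyl)-3-{4-[(2E)-3,7-dimethylocta-2,6-dien-1-yl]-3,5-bis(methoxymethoxy)phenoxy}propanoic acid | OC(=O)C[C@@H](c1ccc(OC(C)=O)cc1)Oc1cc(OCOC)c(C/C=C(\C)CCC=C(C)C)c(OCOC)c1 | intermediate (key-step precursor)
17 | mixed anhydride of 16 and trifluoroacetic acid | O=C(OC(=O)C(F)(F)F)C[C@@H](c1ccc(OC(C)=O)cc1)Oc1cc(OCOC)c(C/C=C(\C)CCC=C(C)C)c(OCOC)c1 | intermediate (not isolated)
18 | (2S)-2-(4-acetoxyphenyl)-6-[(2E)-3,7-dimethylocta-2,6-dien-1-yl]-5,7-bis(methoxymethoxy)-2,3-dihydro-4H-chromen-4-one | CC(C)=CCC/C(C)=C/Cc1c(OCOC)cc2c(c1OCOC)C(=O)C[C@@H](c1ccc(OC(C)=O)cc1)O2 | intermediate (key-step product)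
19 | Bonannione A, (2S)-6-geranyl-5,7-dihydroxy-2-(4-hydroxyphenyl)-2,3-dihydro-4H-chromen-4-one | CC(C)=CCC/C(C)=C/Cc1c(O)cc2c(c1O)C(=O)C[C@@H](c1ccc(O)cc1)O2 | target

Total step count: 11
Longest linear sequence: 8 steps (steps 1, 2, 3, 4, 8, 9, 10, 11)

Steps most likely to fail

1. Step 10. With the acid fully buffered, the mixed anhydride may ionise too slowly, so that intermolecular trifluoroacetylation of ring A by TFAA competes. If acid is allowed to build up instead, acetal loss and cationic cyclisation of the geranyl chain set in. The fallback sets out from 16 and comes back at 18. It replaces the in-situ anhydride by a separately made, much stronger acyl donor that needs no acid catalysis and brings no second acylating agent. Acid 16 would be treated with 1-chloro-N,N,2-trimethylprop-1-en-1-amine in CH2Cl2 at 0 °C to give, under neutral conditions, (3S)-3-(4-acetoxyphenyl)-3-{4-[(2E)-3,7-dimethylocta-2,6-dien-1-yl]-3,5-bis(methoxymethoxy)phenoxy}propanoyl chloride F1. Chloride abstraction from F1 with AgOTf in the presence of 2,6-di-tert-butyl-4-methylpyridine in CH2Cl2 at −78 °C would generate the corresponding acyl trifluoromethanesulfonate F2, which should close onto either equivalent ortho carbon to give 18.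

2. Step 8. The oxyphosphonium intermediate can lose its activated oxygen by β-elimination toward the conjugated cinnamate faster than the phenoxide displaces it, and partial ionisation would erode the configuration. The fallback sets out from 14 and comes back at 16. It carries the carboxyl carbon through the ether formation at the alcohol level, where there is no acidic α-hydrogen.
- LiBH4 in THF would reduce both esters of 14 to (1R)-1-(4-hydroxyphenyl)propane-1,3-diol F3.
- Ac2O with one equivalent of aqueous NaOH at 0 °C would acetylate only the phenoxide, giving 4-[(1R)-1,3-dihydroxypropyl]phenyl acetate F4.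
- TBSCl and imidazole in CH2Cl2 at −10 °C would silylate the primary hydroxyl, giving 4-[(1R)-3-{[tert-butyl(dimethyl)silyl]oxy}-1-hydroxypropyl]phenyl acetate F5.
- Mitsunobu coupling of F5 with 7 (PPh3, DIAD, toluene, 0 °C) would give, with inversion, 4-[(1S)-3-{[tert-butyl(dimethyl)silyl]oxy}-1-{4-[(2E)-3,7-dimethylocta-2,6-dien-1-yl]-3,5-bis(methoxymethoxy)phenoxy}propyl]phenyl acetate F6.
- HF·pyridine in THF/pyridine would remove the silyl group, giving 4-[(1S)-1-{4-[(2E)-3,7-dimethylocta-2,6-dien-1-yl]-3,5-bis(methoxymethoxy)phenoxy}-3-hydroxypropyl]phenyl acetate F7.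
- TEMPO (cat.) with PhI(OAc)2 in MeCN/pH 7 buffer would oxidise the primary alcohol of F7 to acid 16.

3. Step 11. If the acid treatment runs too long, a freed ring A hydroxyl can add to the neighbouring geranyl double bond (chroman formation), HCl or methanol can add to the alkenes, and C2 can epimerise through ring opening. The fallback sets out from 18 and comes back at 19. It removes the two kinds of protecting group separately and without protic acid. TMSOTf and 2,2′-bipyridyl in MeCN at 0 °C, followed by water, would cleave both aryl methoxymethyl ethers through their silyl ethers and give (2S)-2-(4-acetoxyphenyl)-6-[(2E)-3,7-dimethylocta-2,6-dien-1-yl]-5,7-dihydroxy-2,3-dihydro-4H-chromen-4-one F8. Immobilised Candida antarctica lipase B with n-butanol in tert-butyl methyl ether at 40 °C would then transfer the acetyl group of F8 to butanol under neutral conditions and give 19.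

Further compounds
F1 | step 10 | (3S)-3-(4-acetoxyphenyl)-3-{4-[(2E)-3,7-dimethylocta-2,6-dien-1-yl]-3,5-bis(methoxymethoxy)phenoxy}propanoyl chloride | O=C(Cl)C[C@@H](c1ccc(OC(C)=O)cc1)Oc1cc(OCOC)c(C/C=C(\C)CCC=C(C)C)c(OCOC)c1
F2 | step 10 | (3S)-3-(4-acetoxyphenyl)-3-{4-[(2E)-3,7-dimethylocta-2,6-dien-1-yl]-3,5-bis(methoxymethoxy)phenoxy}propanoyl trifluoromethanesulfonate | O=C(OS(=O)(=O)C(F)(F)F)C[C@@H](c1ccc(OC(C)=O)cc1)Oc1cc(OCOC)c(C/C=C(\C)CCC=C(C)C)c(OCOC)c1
F3 | step 8 | (1R)-1-(4-hydroxyphenyl)propane-1,3-diol | OCC[C@@H](O)c1ccc(O)cc1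
F4 | step 8 | 4-[(1R)-1,3-dihydroxypropyl]phenyl acetate | OCC[C@@H](O)c1ccc(OC(C)=O)cc1
F5 | step 8 | 4-[(1R)-3-{[tert-butyl(dimethyl)silyl]oxy}-1-hydroxypropyl]phenyl acetate | CC(C)(C)[Si](C)(C)OCC[C@@H](O)c1ccc(OC(C)=O)cc1
F6 | step 8 | 4-[(1S)-3-{[tert-butyl(dimethyl)silyl]oxy}-1-{4-[(2E)-3,7-dimethylocta-2,6-dien-1-yl]-3,5-bis(methoxymethoxy)phenoxy}propyl]phenyl acetate | CC(C)(C)[Si](C)(C)OCC[C@@H](c1ccc(OC(C)=O)cc1)Oc1cc(OCOC)c(C/C=C(\C)CCC=C(C)C)c(OCOC)c1
F7 | step 8 | 4-[(1S)-1-{4-[(2E)-3,7-dimethylocta-2,6-dien-1-yl]-3,5-bis(methoxymethoxy)phenoxy}-3-hydroxypropyl]phenyl acetate | OCC[C@@H](c1ccc(OC(C)=O)cc1)Oc1cc(OCOC)c(C/C=C(\C)CCC=C(C)C)c(OCOC)c1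
F8 | step 11 | (2S)-2-(4-acetoxyphenyl)-6-[(2E)-3,7-dimethylocta-2,6-dien-1-yl]-5,7-dihydroxy-2,3-dihydro-4H-chromen-4-one | CC(C)=CCC/C(C)=C/Cc1c(O)cc2c(c1O)C(=O)C[C@@H](c1ccc(OC(C)=O)cc1)O2
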